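**Retrosynthetic overview**

- The strategy rests on C3–C4–C5 of the cyclohexene. The three adjacent oxygens, with O3 and O5 cis to each other and both trans to O4, map onto a 1,3-dioxan-5-one (O3 and O5 in the acetal, C4 the ketone) whose two α carbons are bridged by C2–C1(CO2R)–C6.
- The four esters are disconnected to the all-trans triol tert-butyl ester. O3 is told from O5 by its allylic position (MnO2 oxidation, later Luche return), and O4 is reached selectively through a transient 3,5-boronate.
- The C4 carbinol comes from the C4 ketone by hydroxyl-directed reduction after the acetal is opened, not on the bicycle.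
- Key disconnection: C5–C6 (azaenolate SN2 at CH2Br) and C2–C3 (azaenolate addition–elimination at the methoxy-bearing carbon), formed in one pot from the dioxanone SAMP hydrazone and a 2-(bromomethyl)-3-methoxyacrylate.
- Ring order: the dioxane ring is present from the start, the cyclohexene is the only ring built (as a 2,4-dioxabicyclo[3.3.1]nonene), and the dioxane is then opened.

Key step: step 5

Assumption: the lithium azaenolate of 3 is alkylated with the facial sense usual for SAMP hydrazones, which gives the 4S center needed for C5 of the target; the antipodal auxiliary would serve in the same steps if the sense were found reversed.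

**Route**

Step 1
Reactants: 1 2,2-dimethyl-1,3-dioxan-5-one; 2 (S)-1-amino-2-(methoxymethyl)pyrrolidine (SAMP)
Product: 3 SAMP hydrazone of 2,2-dimethyl-1,3-dioxan-5-one
Conditions: benzene, Dean–Stark, reflux
Reagents that add atoms: none
Why: Condensation of the symmetrical ketone with the 1,1-disubstituted hydrazine (hydrazone formation) is driven by azeotropic removal of water and gives a single hydrazone because both α carbons are equivalent.

Step 2
Reactants: 4 tert-butyl propionate
Product: 5 tert-butyl 2-methyl-3-oxopropanoate (formyl ester, largely as its enol)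
Conditions: LiN(iPr)2, THF, −78 °C; HCO2Et, −78 → 0 °C; 1 M HCl
Reagents that add atoms: ethyl formate, CCOC=O
Why: Crossed Claisen condensation (C-formylation) of the lithium ester enolate with a formate that cannot enolize, kept clean by the bulky tert-butyl ester and driven by deprotonation of the product by the released ethoxide.

Step 3
Reactants: 5 tert-butyl 2-methyl-3-oxopropanoate
Product: 6 tert-butyl (E)-3-methoxy-2-methylacrylate
Conditions: Me2SO4, K2CO3, DMF, rt
Reagents that add atoms: dimethyl sulfate, COS(=O)(=O)OC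
Why: O-Alkylation of the potassium enolate of the β-formyl ester with the hard electrophile Me2SO4 in a dipolar aprotic solvent should give the enol ether, mainly as the E isomer with methoxy trans to the ester, as is usual for β-methoxyacrylates.

Step 4
Reactants: 6 tert-butyl (E)-3-methoxy-2-methylacrylate
Product: 7 tert-butyl (Z)-2-(bromomethyl)-3-methoxyacrylate
Conditions: NBS, AIBN (cat.), PhCF3, 85 °C
Reagents that add atoms: N-bromosuccinimide, O=C1CCC(=O)N1Br
Why: Wohl–Ziegler radical bromination at the only allylic C–H position, the C2 methyl group, through an allyl radical stabilized by the ester and the methoxy group; the primary bromide is the stable regioisomer, the geometry is kept (Z only by the change in priorities), and a minor geometric isomer would converge in step 5.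

Step 5
Reactants: 3 SAMP hydrazone of 2,2-dimethyl-1,3-dioxan-5-one; 7 tert-butyl (Z)-2-(bromomethyl)-3-methoxyacrylate
Product: 9 SAMP hydrazone of tert-butyl (1S,5R)-3,3-dimethyl-9-oxo-2,4-dioxabicyclo[3.3.1]non-6-ene-7-carboxylate, via monoalkylated hydrazone 8 (not isolated)
Conditions: tBuLi, THF, −78 °C; 7, −100 → −78 °C; then LiN(iPr)2, −78 → 0 °C; aq. NH4Cl
Reagents that add atoms: none
Why: Proposed new method: tBuLi converts 3 into its chelated lithium azaenolate, which displaces the primary allylic bromide of 7 by SN2 on the face left open by the auxiliary, so that C5 of the target (4S in the dioxanone) is set by the SAMP methoxymethyl group as in the known α-alkylation of this hydrazone. LiN(iPr)2, a base that should not add to the hindered vinylogous carbonate, then removes a proton from the unsubstituted α′ carbon, and the new azaenolate adds to the methoxy-bearing alkene carbon in a 6-endo-trig conjugate addition whose ester enolate expels methoxide, which restores C1=C2 and closes the cyclohexene as the second ring of the 2,4-dioxabicyclo[3.3.1]nonene. The closest known reactions are the α,α′-annulation of ketone enamines with 2-(bromomethyl)acrylates and the stepwise α,α′-bisalkylation of this SAMP hydrazone; new here are the azaenolate as nucleophile in both stages and the β-methoxy leaving group. The second stereocenter (C3 of the target) is fixed by the tether, because the three-carbon bridge can span the two α carbons only on one face of the dioxane, and this must override the trans preference that the auxiliary shows in intermolecular second alkylations. The step needs site selectivity for CH2Br over the methoxy-bearing carbon in the first bond formation, since the reverse order would make the auxiliary-controlled carbon the allylic one and give the enantiomeric bicycle; the donor methoxy group, which deactivates and shields the β carbon, and the low temperature should secure it. It also needs α′ over α selectivity in the second metalation, which the known preference for the less substituted carbon supplies.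

Step 6
Reactants: 9 SAMP hydrazone of the bicyclic ketone
Product: 10 tert-butyl (1S,5R)-3,3-dimethyl-9-oxo-2,4-dioxabicyclo[3.3.1]non-6-ene-7-carboxylate
Conditions: sat. aq. (CO2H)2, Et2O, rt
Reagents that add atoms: water, O
Why: Two-phase hydrolysis of the SAMP hydrazone with oxalic acid, a cleavage mild enough to leave the acetonide, the tert-butyl ester and the bridgehead stereocenters (which cannot enolize) untouched, with the auxiliary recovered from the aqueous phase.

Step 7
Reactants: 10 tert-butyl (1S,5R)-3,3-dimethyl-9-oxo-2,4-dioxabicyclo[3.3.1]non-6-ene-7-carboxylate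
Product: 12 tert-butyl (3R,4R,5S)-3,4,5-trihydroxycyclohex-1-ene-1-carboxylate, via dihydroxy ketone 11 (not isolated)
Conditions: AcOH/H2O (4:1), rt; concentrate cold (toluene azeotrope); then Me4NBH(OAc)3, MeCN/AcOH (1:1), −25 °C
Reagents that add atoms: none
Why: The strained bicyclic acetonide is hydrolysed by aqueous acetic acid and the freed ketol is reduced at once by the Evans–Saksena protocol, in which the two cis α-hydroxyls exchange onto boron and deliver hydride to the carbonyl face they occupy, so that the C4 hydroxyl comes out trans to both (4R, all-equatorial triol); the reduction is deliberately not run on 10, where the exo methyl of the acetonide is expected to lie over the dioxane face of the ketone, so that external hydride would enter from the carbocycle side and give the all-cis epimer.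

Step 8
Reactants: 12 tert-butyl (3R,4R,5S)-3,4,5-trihydroxycyclohex-1-ene-1-carboxylate
Product: 15 tert-butyl (3R,4R,5S)-3,5-dihydroxy-4-{[(E)-2-methylbut-2-enoyl]oxy}cyclohex-1-ene-1-carboxylate, via phenylboronate 13 (not isolated), via tigloylated phenylboronate 14 (not isolated)
Conditions: PhB(OH)2, 4 Å sieves, CH2Cl2, rt; then tigloyl chloride, pyridine, DMAP (cat.), 0 °C → rt; then propane-1,3-diol, acetone, rt
Reagents that add atoms: tigloyl chloride, C/C=C(\C)C(Cl)=O
Why: Transient masking of a cis-1,3-diol as a six-membered phenylboronate, known for all-trans 1,2,3-triols on six-membered rings, which flip to the triaxial conformer and expose only the central hydroxyl; DMAP-catalysed acylation then places the tiglate on O4, and neutral transesterification with propane-1,3-diol frees O3 and O5 without acyl migration.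

Step 9
Reactants: 15 tert-butyl (3R,4R,5S)-3,5-dihydroxy-4-(tigloyloxy)cyclohex-1-ene-1-carboxylate
Product: 16 tert-butyl (4R,5S)-5-hydroxy-4-{[(E)-2-methylbut-2-enoyl]oxy}-3-oxocyclohex-1-ene-1-carboxylate
Conditions: activated MnO2 (excess), CH2Cl2, rt
Reagents that add atoms: none
Why: Activated MnO2 oxidizes only the allylic C3 carbinol (its C–H bond is pseudoaxial and aligned with the alkene) and leaves the saturated C5 carbinol, which tells O3 from O5.

Step 10
Reactants: 16 tert-butyl (4R,5S)-5-hydroxy-3-oxo-4-(tigloyloxy)cyclohex-1-ene-1-carboxylate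
Product: 17 tert-butyl (4R,5S)-5-acetoxy-4-{[(E)-2-methylbut-2-enoyl]oxy}-3-oxocyclohex-1-ene-1-carboxylate
Conditions: Ac2O, pyridine, CH2Cl2, 0 °C
Reagents that add atoms: acetic anhydride, CC(=O)OC(C)=O
Why: Acetylation of the only free hydroxyl with Ac2O and the weak base pyridine at 0 °C, conditions under which β-acetoxy ketones normally survive without E1cB loss of acetate.

Step 11
Reactants: 17 tert-butyl (4R,5S)-5-acetoxy-3-oxo-4-(tigloyloxy)cyclohex-1-ene-1-carboxylate
Product: 18 tert-butyl (3R,4S,5S)-5-acetoxy-3-hydroxy-4-{[(E)-2-methylbut-2-enoyl]oxy}cyclohex-1-ene-1-carboxylate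
Conditions: NaBH4, CeCl3·7H2O, MeOH, −78 °C; AcOH quench
Reagents that add atoms: none
Why: Luche 1,2-reduction of the enone; with the C4 and C5 esters trans-diequatorial, axial hydride addition anti to the pseudoaxial C4–H should give the pseudoequatorial C3 alcohol trans to the C4 tiglate (3R), and the cold, nearly neutral medium limits β-elimination and acyl migration.

Step 12
Reactants: 18 tert-butyl (3R,4S,5S)-5-acetoxy-3-hydroxy-4-(tigloyloxy)cyclohex-1-ene-1-carboxylate
Product: 19 tert-butyl (3R,4R,5S)-5-acetoxy-3-[(6-methylheptanoyl)oxy]-4-{[(E)-2-methylbut-2-enoyl]oxy}cyclohex-1-ene-1-carboxylate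
Conditions: 6-methylheptanoic acid, DCC, DMAP (cat.), CH2Cl2, 0 °C → rt
Reagents that add atoms: 6-methylheptanoic acid, CC(C)CCCCC(=O)O
Why: Steglich esterification of the single free secondary alcohol with the carboxylic acid, without change at the stereocenters.

Step 13
Reactants: 19 tert-butyl ester of the target
Product: 20 (3R,4R,5S)-5-acetoxy-3-[(6-methylheptanoyl)oxy]-4-{[(E)-2-methylbut-2-enoyl]oxy}cyclohex-1-ene-1-carboxylic acid (CNP0225437.1)
Conditions: TFA/CH2Cl2 (1:4), 0 °C → rt
Reagents that add atoms: none
Why: Acidolysis of the tert-butyl ester through the tert-butyl cation (lost as isobutene) frees the acid, while the three secondary esters are stable to anhydrous TFA and the allylic C3–O bond does not ionize next to the electron-poor alkene.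

**Compound list**

1 | 2,2-dimethyl-1,3-dioxan-5-one | CC1(C)OCC(=O)CO1 | starting material
2 | (S)-1-amino-2-(methoxymethyl)pyrrolidine (SAMP) | COC[C@@H]1CCCN1N | starting material
3 | SAMP hydrazone of 2,2-dimethyl-1,3-dioxan-5-one | COC[C@@H]1CCCN1N=C1COC(C)(C)OC1 | intermediate
4 | tert-butyl propionate | CCC(=O)OC(C)(C)C | starting material
5 | tert-butyl 2-methyl-3-oxopropanoate | CC(C=O)C(=O)OC(C)(C)C | intermediate
6 | tert-butyl (E)-3-methoxy-2-methylacrylate | CO/C=C(\C)C(=O)OC(C)(C)C | intermediate
7 | tert-butyl (Z)-2-(bromomethyl)-3-methoxyacrylate | CO/C=C(\CBr)C(=O)OC(C)(C)C | intermediate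
8 | SAMP hydrazone of tert-butyl (E)-2-{[(4S)-2,2-dimethyl-5-oxo-1,3-dioxan-4-yl]methyl}-3-methoxyacrylate (monoalkylated hydrazone) | COC[C@@H]1CCCN1N=C1COC(C)(C)O[C@H]1C/C(=C\OC)C(=O)OC(C)(C)C | intermediate
9 | SAMP hydrazone of tert-butyl (1S,5R)-3,3-dimethyl-9-oxo-2,4-dioxabicyclo[3.3.1]non-6-ene-7-carboxylate | COC[C@@H]1CCCN1N=C2[C@@H]3CC(C(=O)OC(C)(C)C)=C[C@H]2OC(C)(C)O3 | intermediate
10 | tert-butyl (1S,5R)-3,3-dimethyl-9-oxo-2,4-dioxabicyclo[3.3.1]non-6-ene-7-carboxylate | O=C1[C@@H]2CC(C(=O)OC(C)(C)C)=C[C@H]1OC(C)(C)O2 | intermediate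
11 | tert-butyl (3R,5S)-3,5-dihydroxy-4-oxocyclohex-1-ene-1-carboxylate (dihydroxy ketone) | O=C1[C@@H](O)CC(C(=O)OC(C)(C)C)=C[C@H]1O | intermediate
12 | tert-butyl (3R,4R,5S)-3,4,5-trihydroxycyclohex-1-ene-1-carboxylate | O[C@@H]1[C@@H](O)CC(C(=O)OC(C)(C)C)=C[C@H]1O | intermediate
13 | tert-butyl (1S,5R,9R)-9-hydroxy-3-phenyl-2,4-dioxa-3-borabicyclo[3.3.1]non-6-ene-7-carboxylate (phenylboronate) | O[C@@H]1[C@@H]2CC(C(=O)OC(C)(C)C)=C[C@H]1OB(c1ccccc1)O2 | intermediate
14 | tert-butyl (1S,5R,9R)-9-{[(E)-2-methylbut-2-enoyl]oxy}-3-phenyl-2,4-dioxa-3-borabicyclo[3.3.1]non-6-ene-7-carboxylate (tigloylated phenylboronate) | C/C=C(\C)C(=O)O[C@@H]1[C@@H]2CC(C(=O)OC(C)(C)C)=C[C@H]1OB(c1ccccc1)O2 | intermediate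
15 | tert-butyl (3R,4R,5S)-3,5-dihydroxy-4-{[(E)-2-methylbut-2-enoyl]oxy}cyclohex-1-ene-1-carboxylate | C/C=C(\C)C(=O)O[C@@H]1[C@@H](O)CC(C(=O)OC(C)(C)C)=C[C@H]1O | intermediate
16 | tert-butyl (4R,5S)-5-hydroxy-4-{[(E)-2-methylbut-2-enoyl]oxy}-3-oxocyclohex-1-ene-1-carboxylate | C/C=C(\C)C(=O)O[C@@H]1[C@@H](O)CC(C(=O)OC(C)(C)C)=CC1=O | intermediate
17 | tert-butyl (4R,5S)-5-acetoxy-4-{[(E)-2-methylbut-2-enoyl]oxy}-3-oxocyclohex-1-ene-1-carboxylate | C/C=C(\C)C(=O)O[C@@H]1[C@@H](OC(C)=O)CC(C(=O)OC(C)(C)C)=CC1=O | intermediate
18 | tert-butyl (3R,4S,5S)-5-acetoxy-3-hydroxy-4-{[(E)-2-methylbut-2-enoyl]oxy}cyclohex-1-ene-1-carboxylate | C/C=C(\C)C(=O)O[C@@H]1[C@@H](OC(C)=O)CC(C(=O)OC(C)(C)C)=C[C@H]1O | intermediate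
19 | tert-butyl (3R,4R,5S)-5-acetoxy-3-[(6-methylheptanoyl)oxy]-4-{[(E)-2-methylbut-2-enoyl]oxy}cyclohex-1-ene-1-carboxylate | C/C=C(\C)C(=O)O[C@@H]1[C@@H](OC(C)=O)CC(C(=O)OC(C)(C)C)=C[C@H]1OC(=O)CCCCC(C)C | intermediate
20 | (3R,4R,5S)-5-acetoxy-3-[(6-methylheptanoyl)oxy]-4-{[(E)-2-methylbut-2-enoyl]oxy}cyclohex-1-ene-1-carboxylic acid | C/C=C(\C)C(=O)O[C@@H]1[C@@H](OC(C)=O)CC(C(=O)O)=C[C@H]1OC(=O)CCCCC(C)C | target

**Step count and risks**

Total step count: 13. Longest linear sequence: 12 steps (4 → 20, steps 2–13).

Steps most likely to fail: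

1. Step 5 (proposed new method). After the first alkylation, the second metalation may be slow, or the auxiliary, mismatched for a cis closure, may hold the azaenolate face away from the tether, so that the ring does not close or intermolecular products form. The fallback sets out from 3 and 7 and uses known chemistry. Only the first alkylation is run, and the monoalkylated hydrazone 8 is isolated and cleaved with saturated aqueous oxalic acid to tert-butyl (E)-2-{[(4S)-2,2-dimethyl-5-oxo-1,3-dioxan-4-yl]methyl}-3-methoxyacrylate F1. Kinetic deprotonation of this ketone at the unsubstituted α′ carbon with LiN(iPr)2 in THF at −78 °C, followed by warming, lets the lithium enolate, now free of the auxiliary, close by intramolecular conjugate addition and loss of methoxide. This gives ketone 10, where the route is rejoined.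

2. Step 10. The β-acetoxy enone may lose acetic acid by base-induced elimination, during acetylation or in the following Luche reduction, and aromatize to a hydroxybenzoate. The fallback sets out from 16 and keeps a poor leaving group on O5 while C3 is a ketone. Silylation (Et3SiCl, imidazole, DMF, 0 °C) gives tert-butyl (4R,5S)-4-{[(E)-2-methylbut-2-enoyl]oxy}-3-oxo-5-[(triethylsilyl)oxy]cyclohex-1-ene-1-carboxylate F4. Luche reduction gives tert-butyl (3R,4S,5S)-3-hydroxy-4-{[(E)-2-methylbut-2-enoyl]oxy}-5-[(triethylsilyl)oxy]cyclohex-1-ene-1-carboxylate F5. Steglich esterification with 6-methylheptanoic acid gives tert-butyl (3R,4S,5S)-3-[(6-methylheptanoyl)oxy]-4-{[(E)-2-methylbut-2-enoyl]oxy}-5-[(triethylsilyl)oxy]cyclohex-1-ene-1-carboxylate F6. HF·pyridine in THF frees tert-butyl (3R,4R,5S)-5-hydroxy-3-[(6-methylheptanoyl)oxy]-4-{[(E)-2-methylbut-2-enoyl]oxy}cyclohex-1-ene-1-carboxylate F7. Acetylation (Ac2O, pyridine, DMAP) then gives 19, where the route is rejoined.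

3. Step 8. Boronate bridging may be incomplete or may engage a trans-vicinal diol instead of O3/O5, so that the tigloyl group ends on O3 or O5. The fallback sets out from 12 and relies on steric differentiation instead. Silylation with tBuMe2SiCl (2.2 equiv) and imidazole in DMF should spare the flanked central hydroxyl and give tert-butyl (3R,4R,5S)-3,5-bis[(tert-butyldimethylsilyl)oxy]-4-hydroxycyclohex-1-ene-1-carboxylate F2. Acylation with tigloyl chloride, Et3N and DMAP gives tert-butyl (3R,4R,5S)-3,5-bis[(tert-butyldimethylsilyl)oxy]-4-{[(E)-2-methylbut-2-enoyl]oxy}cyclohex-1-ene-1-carboxylate F3. HF·pyridine in THF then removes both silyl groups to give 15, where the route is rejoined.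

**Further compounds**

F1 | step 5 | tert-butyl (E)-2-{[(4S)-2,2-dimethyl-5-oxo-1,3-dioxan-4-yl]methyl}-3-methoxyacrylate | O=C1COC(C)(C)O[C@H]1C/C(=C\OC)C(=O)OC(C)(C)C
F2 | step 8 | tert-butyl (3R,4R,5S)-3,5-bis[(tert-butyldimethylsilyl)oxy]-4-hydroxycyclohex-1-ene-1-carboxylate | O[C@@H]1[C@@H](O[Si](C)(C)C(C)(C)C)CC(C(=O)OC(C)(C)C)=C[C@H]1O[Si](C)(C)C(C)(C)C
F3 | step 8 | tert-butyl (3R,4R,5S)-3,5-bis[(tert-butyldimethylsilyl)oxy]-4-{[(E)-2-methylbut-2-enoyl]oxy}cyclohex-1-ene-1-carboxylate | C/C=C(\C)C(=O)O[C@@H]1[C@@H](O[Si](C)(C)C(C)(C)C)CC(C(=O)OC(C)(C)C)=C[C@H]1O[Si](C)(C)C(C)(C)C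
F4 | step 10 | tert-butyl (4R,5S)-4-{[(E)-2-methylbut-2-enoyl]oxy}-3-oxo-5-[(triethylsilyl)oxy]cyclohex-1-ene-1-carboxylate | C/C=C(\C)C(=O)O[C@@H]1[C@@H](O[Si](CC)(CC)CC)CC(C(=O)OC(C)(C)C)=CC1=O
F5 | step 10 | tert-butyl (3R,4S,5S)-3-hydroxy-4-{[(E)-2-methylbut-2-enoyl]oxy}-5-[(triethylsilyl)oxy]cyclohex-1-ene-1-carboxylate | C/C=C(\C)C(=O)O[C@@H]1[C@@H](O[Si](CC)(CC)CC)CC(C(=O)OC(C)(C)C)=C[C@H]1O
F6 | step 10 | tert-butyl (3R,4S,5S)-3-[(6-methylheptanoyl)oxy]-4-{[(E)-2-methylbut-2-enoyl]oxy}-5-[(triethylsilyl)oxy]cyclohex-1-ene-1-carboxylate | C/C=C(\C)C(=O)O[C@@H]1[C@@H](O[Si](CC)(CC)CC)CC(C(=O)OC(C)(C)C)=C[C@H]1OC(=O)CCCCC(C)C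
F7 | step 10 | tert-butyl (3R,4R,5S)-5-hydroxy-3-[(6-methylheptanoyl)oxy]-4-{[(E)-2-methylbut-2-enoyl]oxy}cyclohex-1-ene-1-carboxylate | C/C=C(\C)C(=O)O[C@@H]1[C@@H](O)CC(C(=O)OC(C)(C)C)=C[C@H]1OC(=O)CCCCC(C)C
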